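The double product is the species to follow, since it sets how far the share of first product (the selectivity) falls late in a flask.

| flask | substrate | partner | remark | time |
|---|---|---|---|---|
| delta | 20 mM | 1.2 equiv | run made earlier |  |
| alpha | 13 mM | 1.2 equiv | run made earlier |  |
| theta | 30 mM | 1.2 equiv | run made earlier |  |
| blue | 20 mM | 1.20 equiv | everything together at the start | 20 min |
| grey | 20 mM (fed, over 12 min) | 1.20 equiv | all else is in the flask from the start; the feed brings no volume worth counting | 20 min |
| teal | 20 mM (in portions, 3, over 12 min) | 1.20 equiv | first portion at the start, last at 12 min | 20 min |
| green | 20 mM | 1.20 equiv (fed, over 12 min) | all else is in the flask from the start; the feed brings no volume worth counting | 20 min |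

- delta (time / min: first product / %, double product / %): 1.50: 20.3, 2.1; 3.00: 25.8, 4.3; 5.00: 26.5, 5.7; 6.00: 26.6, 7.1; 8.00: 26.2, 8.8; 10.0: 25.5, 9.1; 12.0: 26.3, 9.8
- alpha (time / min: first product / %, double product / %): 1.00: 14.4, 0.5; 3.00: 21.4, 3.2; 6.00: 24.5, 6.3; 8.00: 26.7, 5.9; 12.0: 26.1, 8.1; 15.0: 26.6, 8.3; 20.0: 25.7, 9.7
- theta (time / min: first product / %, double product / %): 1.50: 23.3, 2.7; 2.50: 25.4, 6.3; 4.00: 25.1, 6.6; 6.00: 26.5, 9.5; 8.00: 25.9, 11.1; 12.0: 24.8, 12.0; 20.0: 24.7, 13.9

(each reading ± 0.5 percentage points)

1. the flask with the highest share of first product in first product plus double product ("all alike" if they lie within 1.5 percentage points) (blue / grey / teal / green / all alike)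
2. share of first product in first product plus double product at the end, blue
3. share of first product in first product plus double product at the end, grey
4. share of first product in first product plus double product at the end, teal
5. share of first product in first product plus double product at the end, green

- a species is counted by the substrate in it: one idle adduct counts as two
- amounts and yields of first product count idle adduct too
- the numbers in the tables scatter by 0.5 percentage points (one standard deviation)
- candidate steps: substrate + partner -> first product; substrate + partner -> other mono adduct; partner + first product -> double product; partner + other mono adduct -> double product; substrate + first product <-> idle adduct; partner <-> dormant form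
- in an amount of first product, one idle adduct counts as one first product

This reckoning, separate from the forecast, is made for blue, which has delta's charges, although delta stops at 12.0 min.

1. Late readings give the double product's gain per minute. Alpha gives 0.00200 min⁻¹ of the charge and theta 0.00238 min⁻¹, and with readings that scatter by 0.5 percentage points these two gains are not told apart.
2. Blue's concentration lies between these two, so their mean is taken as the tail gain, the fraction of the charge that becomes double product each late minute: 0.00219 min⁻¹. It is a reading and carries the scatter.
3. Carried from delta's last reading to 20 min, the double product reaches 11.6%. With first product held at 26.3%, the share is 69.4%.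
4. The weak link is that held first product, since the new double product must come from a mono adduct. In theta, first product fell by 0.409 of each unit of double product gained after 6.00 min. Putting the gain from step 3 back in leaves 25.6% of first product, so blue's share becomes 68.9%.

The forecast gives blue 69%, grey 63%, teal 65.5% and green 70%, and it picks green: “Green is therefore only marginally best”.

The flasks give blue 68.2%, grey 66.4%, teal 59.4% and green 72.1%, so the pick is green. Teal lies 6.1 points below the forecast.

    substrate + partner → first product (k = 0.277 L mol⁻¹ s⁻¹)
    substrate + partner → other mono adduct (k = 0.501 L mol⁻¹ s⁻¹)
    partner + first product → double product (k = 0.107 L mol⁻¹ s⁻¹)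
    partner + other mono adduct → double product (k = 0.0204 L mol⁻¹ s⁻¹)
    substrate + first product ⇌ idle adduct, settled at all times (K = 23.7 L mol⁻¹)
    partner ⇌ dormant form (K = 2.50, k = 6.69 × 10⁻⁴ s⁻¹)

Carried from teal's last addition, the tail gain takes its double product from 11.0% to 12.8%, and teal ends at 13.1%. Teal's late gain thus fits the tail gain, and at 12 min teal already holds 11.0% of double product against green's 4.88%. Striking out partner + first product narrows the gap between green and teal from 13 points to 4.5 points, the largest single effect, though not the main reason.

For green read at 30 min, the tail gain gives double product 12.2%, first product 25.0% and a share of 67.2%. The computed flask holds 12.1% and 25.3%, with a share of 67.7%.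

Readings and results were computed with made-up constants.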